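**Retrosynthetic overview**
1. The 1,2-dioxane is closed last through its C3–O bond: a tertiary peroxide anion opens a cis-β-lactone at the alkyl carbon with inversion, and the freed carboxylate is methylated.
2. The tertiary C–OO bond comes from Markovnikov hydroperoxysilylation of a 1,1-disubstituted alkene; the cis-β-lactone (C2 and C3 of the propanoate arm) comes from an aldehyde by cinchona-catalysed ketene–aldehyde [2+2].
3. The aldehyde arm is built on a ring B 7-ene ester by Weinreb ketone synthesis with a dioxolanyl-ethyl Grignard reagent, Wittig methylenation and acetal hydrolysis.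
4. The 7-ene ester comes from ent-ambreinolide by acid eliminative ring opening; ent-ambreinolide comes from farnesylacetic acid by catalytic asymmetric polyene cyclisation; the acid comes from farnesyl bromide and acetic acid.
5. Ring order: ring A, ring B, δ-lactone (opened again), β-lactone (temporary), 1,2-dioxane last.

Assumption: the target is taken exactly as the given SMILES (decalin 1R,4aR,8aR, i.e. the ent-drimane series; side chain 2S,3S,6S). The IDPi enantiomer in step 2 is the mirror image of the one that gives natural (+)-sclareolide from homofarnesic acid; O-trimethylsilylquinidine in step 7 is assumed to give the (4R)-lactone, otherwise O-trimethylsilylquinine is used.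

Abbreviation: Dec = (1R,4aR,8aR)-2,5,5,8a-tetramethyl-1,4,4a,5,6,7,8,8a-octahydronaphthalen-1-yl.

**Step 1**
Reactants: 1 (2E,6E)-farnesyl bromide; 2 acetic acid
Product: 4 (4E,8E)-5,9,13-trimethyltetradeca-4,8,12-trienoic acid (farnesylacetic acid), via dilithium acetate dianion 3 (not isolated)
Conditions: 2, LDA (2.2 equiv), THF–HMPA, 0 °C; then 1, 0 °C to rt; aq. HCl
Reagents that add atoms: lithium diisopropylamide, [Li+].CC(C)[N-]C(C)C (its Li+ is in 3 only)
Why: Carboxylic acid dianion alkylation; the enediolate attacks the primary allylic bromide by SN2 at the α-carbon, which adds the two-carbon acid arm and leaves both E-alkenes untouched.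

**Step 2**
Reactants: 4 farnesylacetic acid
Product: 5 ent-ambreinolide, (4aS,6aR,10aR,10bS)-4a,7,7,10a-tetramethyldodecahydro-3H-benzo[f]chromen-3-one
Conditions: IDPi acid (2 mol%; NH-bridged bis-phosphoryl imidodiphosphorimidate of 3,3'-bis(spiro[cyclopentane-1,9'-fluoren]-2'-yl)-1,1'-bi-2-naphthol, each P=N–SO2C10F7), perfluoro-tert-butanol, −20 °C
Reagents that add atoms: none
Why: Confined chiral Brønsted acid polyene cyclisation (Stork–Eschenmoser chair–chair course); anti addition across the two E-alkenes fixes the trans-decalin, the equatorial C9 arm and the trans-fused lactone, while the catalyst pocket chooses the alkene face that is protonated and so sets the absolute configuration at C5, C8, C9 and C10.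

**Step 3**
Reactants: 5 ent-ambreinolide
Product: 6 methyl 3-(Dec)propanoate (ring B 7-ene ester)
Conditions: conc. H2SO4, MeOH, 40 °C; AgNO3–SiO2 chromatography
Reagents that add atoms: methanol, CO
Why: Acid-catalysed alkyl–oxygen cleavage of the tertiary lactone gives the C8 cation, E1 loss of the axial C7 proton gives the ring B 7-ene as main isomer (8(17)- and 8-ene isomers are removed on silver-silica), and Fischer esterification stops re-lactonisation; no stereocentre is formed and C5, C9 and C10 are untouched.

**Step 4**
Reactants: 6 ring B 7-ene ester; 7 [2-(1,3-dioxolan-2-yl)ethyl]magnesium bromide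
Product: 9 1-(1,3-dioxolan-2-yl)-5-(Dec)pentan-3-one, via N-methoxy-N-methylamide 8 (not isolated)
Conditions: MeNH(OMe)·HCl (1.5 equiv), i-PrMgCl (3.0 equiv), THF, −20 °C; then 7 (2 equiv), −20 °C to rt; aq. NH4Cl
Reagents that add atoms: N,O-dimethylhydroxylamine hydrochloride, CNOC.Cl (its N(OMe)Me group is in 8 only and leaves again on the way to 9)
Why: Telescoped Weinreb ketone synthesis; the magnesium amide turns the ester into the Weinreb amide, and the five-membered magnesium chelate of the Grignard adduct blocks a second addition until work-up.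

**Step 5**
Reactants: 9 ketone acetal
Product: 10 2-[3-methylidene-5-(Dec)pentyl]-1,3-dioxolane
Conditions: Ph3PCH3Br, KOtBu, THF, 0 °C to rt
Reagents that add atoms: methyltriphenylphosphonium bromide, C[P+](c1ccccc1)(c1ccccc1)c1ccccc1.[Br-]
Why: Wittig methylenation of an unhindered dialkyl ketone; the acetal and the trisubstituted ring alkene are inert to the ylide.

**Step 6**
Reactants: 10 methylidene acetal
Product: 11 4-methylidene-6-(Dec)hexanal
Conditions: PPTS (0.2 equiv), acetone–H2O 9:1, 55 °C
Reagents that add atoms: water, O
Why: Mild acid-catalysed acetal hydrolysis (transacetalisation to acetone); the buffered acid is too weak to protonate either alkene or to start a Prins reaction.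

**Step 7**
Reactants: 11 aldehyde; 12 propanoyl chloride
Product: 14 (3S,4R)-3-methyl-4-[3-methylidene-5-(Dec)pentyl]oxetan-2-one, via methylketene 13 (not isolated)
Conditions: 12 (2 equiv, slow addition), i-Pr2NEt, O-trimethylsilylquinidine (10 mol%), LiClO4, CH2Cl2–Et2O, −78 °C
Reagents that add atoms: none
Why: Acyl halide–aldehyde cyclocondensation (Wynberg-type cinchona-catalysed ketene–aldehyde [2+2]); the chiral ammonium enolate adds to the lithium-activated aldehyde through a closed transition state, which gives the cis-lactone and sets both new centres (3S,4R) under catalyst control.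

**Step 8**
Reactants: 14 cis-β-lactone
Product: 15 (3S,4R)-3-methyl-4-[(3S)-3-methyl-5-(Dec)-3-(triethylsilylperoxy)pentyl]oxetan-2-one
Conditions: Co(thd)2 [cobalt bis(2,2,6,6-tetramethylheptane-3,5-dionate)] (5 mol%), O2 (1 atm), Et3SiH (2 equiv), ClCH2CH2Cl, rt, stopped at full conversion of the terminal alkene
Reagents that add atoms: dioxygen, O=O; triethylsilane, CC[SiH](CC)CC
Why: Mukaiyama–Isayama hydroperoxysilylation; cobalt hydride transfers H to the CH2 terminus of the more accessible 1,1-disubstituted alkene, O2 traps the tertiary radical and the peroxide is silylated (Markovnikov C–O bond). The new centre is remote from all others and forms without control, so 15 is a roughly 1:1 pair of epimers at the peroxide carbon that is carried on and separated after step 9.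

**Step 9**
Reactants: 15 silyl peroxide β-lactone
Product: 18 methyl (2S)-2-[(3S,6S)-6-methyl-6-[2-(Dec)ethyl]-1,2-dioxan-3-yl]propanoate (target), via cesium peroxide 16 (not isolated), via cesium carboxylate 17 (not isolated)
Conditions: CsF (1.2 equiv), 18-crown-6, MeCN (0.01 M), 0 °C to rt; then MeI, rt; chromatography/HPLC to remove the 6-epimer
Reagents that add atoms: iodomethane, CI; cesium fluoride, [Cs+].[F-] (its Cs+ is the counter-ion of 16 and 17 only)
Why: Proposed new method: fluoride removes the silyl group to give the tertiary peroxide anion 16, which attacks the β-lactone at its alkyl carbon in a 6-exo-tet SN2 alkyl–oxygen cleavage (driven by ring strain and the α-effect; acyl attack would need an eight-membered ring), so the C3–O bond and the 1,2-dioxane form with inversion and the (3S,4R)-cis-lactone becomes the 2,3-anti (2S,3S) carboxylate 17, which MeI esterifies; the closest known reaction types are the SN2 alkyl–oxygen opening of β-lactones by azide, thiolate and carboxylate nucleophiles and the intramolecular opening of oxetanes or displacement of sulfonates by hydroperoxides, but a peroxide nucleophile has not been shown on a β-lactone.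

**Compound list**
1 | (2E,6E)-farnesyl bromide | CC(C)=CCC/C(C)=C/CC/C(C)=C/CBr | starting material
2 | acetic acid | CC(=O)O | starting material
3 | dilithium acetate dianion | [Li+].[Li+].[CH2-]C([O-])=O | intermediate (not isolated)
4 | (4E,8E)-5,9,13-trimethyltetradeca-4,8,12-trienoic acid | CC(C)=CCC/C(C)=C/CC/C(C)=C/CCC(=O)O | intermediate
5 | ent-ambreinolide (4aS,6aR,10aR,10bS) | C[C@@]12CCCC([C@H]1CC[C@]3([C@H]2CCC(=O)O3)C)(C)C | intermediate
6 | methyl 3-(Dec)propanoate | COC(=O)CC[C@@H]1C(C)=CC[C@@H]2C(C)(C)CCC[C@@]12C | intermediate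
7 | [2-(1,3-dioxolan-2-yl)ethyl]magnesium bromide | Br[Mg]CCC1OCCO1 | starting material
8 | N-methoxy-N-methyl-3-(Dec)propanamide | CON(C)C(=O)CC[C@@H]1C(C)=CC[C@@H]2C(C)(C)CCC[C@@]12C | intermediate (not isolated)
9 | 1-(1,3-dioxolan-2-yl)-5-(Dec)pentan-3-one | O=C(CCC1OCCO1)CC[C@@H]2C(C)=CC[C@@H]3C(C)(C)CCC[C@@]23C | intermediate
10 | 2-[3-methylidene-5-(Dec)pentyl]-1,3-dioxolane | C=C(CCC1OCCO1)CC[C@@H]2C(C)=CC[C@@H]3C(C)(C)CCC[C@@]23C | intermediate
11 | 4-methylidene-6-(Dec)hexanal | C=C(CCC=O)CC[C@@H]1C(C)=CC[C@@H]2C(C)(C)CCC[C@@]12C | intermediate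
12 | propanoyl chloride | CCC(Cl)=O | starting material
13 | methylketene | CC=C=O | intermediate (not isolated)
14 | (3S,4R)-3-methyl-4-[3-methylidene-5-(Dec)pentyl]oxetan-2-one | C[C@H]1[C@@H](CCC(=C)CC[C@@H]2C(C)=CC[C@@H]3C(C)(C)CCC[C@@]23C)OC1=O | intermediate
15 | (3S,4R)-3-methyl-4-[(3S)-3-methyl-5-(Dec)-3-(triethylsilylperoxy)pentyl]oxetan-2-one (formed with its 3R epimer, about 1:1) | C[C@H]1[C@@H](CC[C@](C)(CC[C@@H]2C(C)=CC[C@@H]3C(C)(C)CCC[C@@]23C)OO[Si](CC)(CC)CC)OC1=O | intermediate
16 | cesium peroxide of 15 (silyl group replaced by Cs+) | [Cs+].C[C@H]1[C@@H](CC[C@](C)(CC[C@@H]2C(C)=CC[C@@H]3C(C)(C)CCC[C@@]23C)O[O-])OC1=O | intermediate (not isolated)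
17 | cesium (2S)-2-[(3S,6S)-6-methyl-6-[2-(Dec)ethyl]-1,2-dioxan-3-yl]propanoate | [Cs+].[O-]C(=O)[C@@H](C)[C@@H]1CC[C@](C)(CC[C@@H]2C(C)=CC[C@@H]3C(C)(C)CCC[C@@]23C)OO1 | intermediate (not isolated)
18 | methyl (2S)-2-[(3S,6S)-6-methyl-6-[2-(Dec)ethyl]-1,2-dioxan-3-yl]propanoate | COC(=O)[C@@H](C)[C@@H]1CC[C@](C)(CC[C@@H]2C(C)=CC[C@@H]3C(C)(C)CCC[C@@]23C)OO1 | target

**Step count and risks**
Total steps: 9. Longest linear sequence: 9 (fully linear from 1 and 2).

Stereocentres: C5, C9, C10 of the decalin are set in step 2; C2 and C3 of the dioxane-propanoate are set in step 7 and C3 is inverted on purpose in step 9. C6 of the dioxane is formed in step 8 without control, so at best half of the material from step 8 onward ends as 18, and the wanted epimer is isolated by chromatography after step 9.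

Three steps most likely to fail:

Step 9 (the proposed new step). The peroxide anion may attack the lactone carbonyl or the lactone may be opened by fluoride. The fallback uses known chemistry and sets out from 11: Wittig reaction with methyl 2-(triphenylphosphoranylidene)propanoate gives methyl (2E)-2-methyl-6-methylidene-8-(Dec)oct-2-enoate F4; Mukaiyama–Isayama hydroperoxysilylation (Co(thd)2, O2, Et3SiH) gives the tertiary silyl peroxide enoate F5; desilylation with HF·pyridine and then Et2NH in CF3CH2OH triggers the intramolecular peroxide conjugate addition, which closes the dioxane and comes back to the route at 18. This known sequence gives a mixture of C2/C3/C6 diastereomers from which 18 is separated by HPLC.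

Step 3. The E1 opening may give too much of the 8(17)- or 8-ene isomers. The fallback sets out from 5: MeNH(OMe)·HCl/AlMe3 opens the lactone to the 8-hydroxy Weinreb amide F2; SOCl2/pyridine at −78 °C dehydrates it through the methyl hydrogens to the exocyclic 8(17)-ene amide F3; cobalt-hydride alkene isomerisation (chlorocobalt N,N'-bis(3,5-di-tert-butylsalicylidene)cyclohexane-1,2-diaminate, PhSiH3, benzene, rt) moves the double bond into ring B towards the less hindered C7. The fallback comes back to the route at 8, here isolated, which takes the Grignard addition of step 4 to give 9.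

Step 2. The acid terminator is one carbon further out than in the substrates on which this catalysis is established, so the enantioselectivity may drop. The fallback sets out from 4: ClSO3H in 2-nitropropane at −78 °C gives racemic ambreinolide F1, which is resolved by preparative chiral SFC on a cellulose carbamate phase; the fallback comes back to the route at 5.

**Further compounds**
F1 | step 2 | racemic ambreinolide (5 and its mirror image, 1:1) | C[C@@]12CCCC([C@H]1CC[C@]3([C@H]2CCC(=O)O3)C)(C)C.C[C@]12CCCC([C@@H]1CC[C@@]3([C@@H]2CCC(=O)O3)C)(C)C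
F2 | step 3 | 8-hydroxy Weinreb amide from ent-ambreinolide | C[C@@]12CCCC([C@H]1CC[C@](O)([C@H]2CCC(=O)N(C)OC)C)(C)C
F3 | step 3 | exocyclic 8(17)-ene Weinreb amide | C[C@@]12CCCC([C@H]1CCC(=C)[C@H]2CCC(=O)N(C)OC)(C)C
F4 | step 9 | methyl (2E)-2-methyl-6-methylidene-8-(Dec)oct-2-enoate | COC(=O)/C(C)=C/CCC(=C)CC[C@@H]1C(C)=CC[C@@H]2C(C)(C)CCC[C@@]12C
F5 | step 9 | methyl (2E)-2,6-dimethyl-8-(Dec)-6-(triethylsilylperoxy)oct-2-enoate (both C6 epimers) | COC(=O)/C(C)=C/CC[C@](C)(CC[C@@H]1C(C)=CC[C@@H]2C(C)(C)CCC[C@@]12C)OO[Si](CC)(CC)CC
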